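The constants were drawn at random within sensible limits; no experiment stands behind them.

0.597 min⁻¹ against 0.426 min⁻¹: in cedar these are my rates for coupling, taken as pseudo-first-order in the coupling partner with the substrate held at its charge, and for the forward draining of intermediate to target and isomer.

in all of them: substrate 2.0 M; coupling partner 0.700 equiv; time 1.5 min
- larch: temperature 55 °C
- cedar: temperature 15 °C
- alder: temperature 35 °C
- ash: temperature −5 °C

    substrate + coupling partner → intermediate + by-product (k1 = 0.035 L mol⁻¹ s⁻¹, Ea1 = 72.0 kJ mol⁻¹)
    intermediate ⇌ target (K2 = 2.9, k2 = 0.044 s⁻¹, Ea2 = 70.0 kJ mol⁻¹, ΔH2 = −37.0 kJ mol⁻¹)
    intermediate ⇌ isomer of the product (K3 = 4.1, k3 = 0.0064 s⁻¹, Ea3 = 94.0 kJ mol⁻¹, ΔH3 = −25.0 kJ mol⁻¹)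
    coupling partner + target → over-reaction product (k4 = 0.0024 L mol⁻¹ s⁻¹, Ea4 = 77.0 kJ mol⁻¹)
    (constants at 35 °C)

- the constants hold at 35 °C; other temperatures follow from the activation energies and enthalpies

1. the flask with the highest amount of intermediate, in percent of the substrate charged ("all alike" if they lie within 1.5 percentage points) (larch / cedar / alder / ash / all alike)
2. final intermediate, as a percentage of the substrate charged, in larch
3. final intermediate, as a percentage of the substrate charged, in cedar
4. final intermediate, as a percentage of the substrate charged, in alder
5. final intermediate, as a percentage of the substrate charged, in ash

I solve two extreme flasks first. If draining did nothing, intermediate would simply be what coupling has made, and the opening rate gives 6.67% of the substrate charge in ash. If coupling were over and the intermediate had equilibrated, it would hold the share of the coupled charge that the equilibrium constants allow, which at larch's temperature is 15.7%.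

Between these extremes stands the crossing time, the moment at which the making of intermediate falls to its draining. For two first-order steps in series, it is the logarithm of the rate ratio divided by the rate difference, so cedar crosses at 1.97 min. That is later than the 1.5 min allowed, so by this reckoning cedar ends short of its peak, at about 29.2%. I read that figure as high, since I hold the substrate at its charge.

By the same reckoning alder crosses at 0.279 min, well before the end. Ash couples at 0.0635 min⁻¹ and drains at 0.0464 min⁻¹, so it crosses at 18.3 min, far beyond the end. Cedar's figure stands above those I have for larch and ash, and alder is past its crossing, so I pick cedar.

The forecast also names cedar, with 15.7% in larch, 25% in cedar, 15.3% in alder and 5.9% in ash, reasoning that at cedar's temperature drainage is slow, “so the most intermediate remains there”. Its cedar figure is lower than mine.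

The simulation gives cedar, with 15.3% in larch, 24.9% in cedar, 14.8% in alder and 5.95% in ash. In cedar, coupling was still running at the end with 49.2% of the coupling partner left, and intermediate was being made 1.31 times faster than it was used up, each step taken net. Cedar ended 76.1% of the way to its reckoned crossing, while ash, left until 15.0 min, stood 82.0% of the way to its own and held 24.8%.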